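**Plan**

- Retrosynthesis: the pyran ring is opened in one retro-oxa-[4+2] step at O1–C2 and C3–C4, giving an A-ring ortho-quinone methide and 4-methoxystyrene. C4 is then traced back to a formyl group on C4a, and the C6–prenyl bond is cut, leaving 3,5-dimethoxyphenol.
- Enabling feature: O1–C8a–C4a–C4 of the benzo ring is a 2-oxybenzyl unit whose C4a has OMe groups ortho (C5) and para (C7), so C4 ionises easily to a quinone methide. C2 carries a p-anisyl group, so C2=C3 is an electron-rich styrene polarised to give C3 to C4 and C2 to O1.
- Forward: the A ring is bought. Prenyl is placed between the two OMe groups by directed lithiation. The resulting phenol is symmetric, so the C4 carbon can only enter at the correct ortho site. The pyran ring is closed last by the cycloaddition, which also brings in the B ring.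
- Stereochemistry: the single stereocentre C2 (S) is set in the ring-forming step by a chiral Brønsted acid. No stereocentre exists before it and none is touched after it.

Key step: step 6

Assumption: the sense of induction of the chiral acid in step 6 cannot be predicted from the aryl-substituted precedents. The catalyst enantiomer that gives the (2S)-product is meant; a small test run would show which one that is.

**Route**

Step 1
Reactants: 1 3,5-dimethoxyphenol
Product: 2 (3,5-dimethoxyphenoxy)tri(propan-2-yl)silane
Conditions: TIPSCl, imidazole, DMF, rt
Reagents that add atoms: triisopropylsilyl chloride, CC(C)[Si](Cl)(C(C)C)C(C)C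
Why: Imidazole-promoted silyl ether formation masks the acidic OH with a bulky, poorly coordinating group that should steer the next metalation away from its own ortho positions.

Step 2
Reactants: 2 (3,5-dimethoxyphenoxy)tri(propan-2-yl)silane; 3 prenyl bromide (1-bromo-3-methylbut-2-ene)
Product: 5 [3,5-dimethoxy-4-(3-methylbut-2-en-1-yl)phenoxy]tri(propan-2-yl)silane, via aryllithium 4 (not isolated)
Conditions: n-BuLi, THF, 0 °C → rt; then CuI (5 mol %), 3, −78 °C → rt
Reagents that add atoms: none
Why: Directed ortho-metalation should take place at the C–H between the two methoxy groups (doubly activated, while the TIPS-oxygen is a poor director), and copper-catalysed SN2 alkylation at the CH2 end of the allylic bromide should give the linear prenyl group.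

Step 3
Reactants: 5 [3,5-dimethoxy-4-(3-methylbut-2-en-1-yl)phenoxy]tri(propan-2-yl)silane
Product: 6 3,5-dimethoxy-4-(3-methylbut-2-en-1-yl)phenol
Conditions: TBAF, THF, 0 °C
Reagents that add atoms: none
Why: Fluoride cleavage of the aryl silyl ether should free a phenol with a mirror plane through C1 and C4, so that its two ortho carbons are equivalent.

Step 4
Reactants: 6 3,5-dimethoxy-4-(3-methylbut-2-en-1-yl)phenol
Product: 8 6-hydroxy-2,4-dimethoxy-3-(3-methylbut-2-en-1-yl)benzaldehyde, via magnesium saligeninate 7 (not isolated)
Conditions: MgCl2, Et3N, (CH2O)n, MeCN, reflux; cold dilute HCl work-up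
Reagents that add atoms: formaldehyde (from paraformaldehyde), C=O
Why: In the magnesium-mediated ortho-formylation (Casnati–Skattebøl) the magnesium phenoxide delivers formaldehyde to the ortho carbon through a chelate and the hydroxymethyl alkoxide is oxidised by a second formaldehyde (Oppenauer-type hydride transfer); only one aldehyde can form from the symmetric phenol, and the non-acidic medium should spare the prenyl group.

Step 5
Reactants: 8 6-hydroxy-2,4-dimethoxy-3-(3-methylbut-2-en-1-yl)benzaldehyde
Product: 9 2-(hydroxymethyl)-3,5-dimethoxy-4-(3-methylbut-2-en-1-yl)phenol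
Conditions: NaBH4, THF/MeOH, 0 °C; pH 7 buffer; used crude at once
Reagents that add atoms: none
Why: Borohydride 1,2-reduction of the aldehyde at low temperature should give the saligenin, which is kept cold and not chromatographed because it ionises easily.

Step 6
Reactants: 9 2-(hydroxymethyl)-3,5-dimethoxy-4-(3-methylbut-2-en-1-yl)phenol; 10 4-methoxystyrene
Product: 12 (2S)-5,7-dimethoxy-2-(4-methoxyphenyl)-6-(3-methylbut-2-en-1-yl)-3,4-dihydro-2H-chromene, via ortho-quinone methide 11 (not isolated)
Conditions: 3,3'-bis(2,4,6-triisopropylphenyl)-H8-BINOL N-triflylphosphoramide (10 mol %, enantiomer giving (2S)-12), 10 (5 equiv), 4 Å MS, toluene, −20 °C, slow addition of 9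
Reagents that add atoms: none
Why: Proposed new method: the chiral acid should protonate the benzylic OH of 9, which leaves with the help of the ortho oxygen and the ortho/para methoxy groups to give the hydrogen-bonded ortho-quinone methide 11 (heterodiene O=C–C=CH2); the terminal CH2 of 4-methoxystyrene then attacks the methide carbon while the developing p-methoxybenzylic cation is captured by the quinone-methide oxygen, a strongly asynchronous inverse-electron-demand oxa-[4+2] cycloaddition inside a chiral ion pair. The closest known reaction type is the chiral Brønsted acid catalysed [4+2] cycloaddition of in situ generated, aryl-substituted ortho-quinone methides (from secondary o-hydroxybenzyl alcohols) with styrenes; a methide-unsubstituted quinone methide from a primary saligenin, where C2 is the only stereocentre, has not been shown. The pyran ring closes as an intermolecular [4+2] annulation in which C3–C4 forms first and O1–C2 second, the latter as a six-membered collapse of oxygen on the benzylic cation. The C2 configuration is controlled by the catalyst alone: the phosphoramide anion stays hydrogen-bonded to the quinone-methide oxygen and its 3,3'-aryl walls should expose only one face of the styrene carbon to that oxygen. The step needs regioselectivity (aryl at C2, secured by the polarisation of both partners), chemoselectivity for the styrene over the prenyl alkene and over Friedel–Crafts attack by electron-rich arene carbons (secured by excess styrene, slow addition of 9 and the concerted pathway open only to the styrene), and kinetic control (low temperature and an acid too weak to reionise the C2–O bond or to protonate the prenyl alkene).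

**Compound list**

1 | 3,5-dimethoxyphenol | COc1cc(O)cc(OC)c1 | starting material
2 | (3,5-dimethoxyphenoxy)tri(propan-2-yl)silane | COc1cc(O[Si](C(C)C)(C(C)C)C(C)C)cc(OC)c1 | intermediate
3 | prenyl bromide (1-bromo-3-methylbut-2-ene) | CC(C)=CCBr | starting material
4 | [2,6-dimethoxy-4-(triisopropylsilyloxy)phenyl]lithium | [Li]c1c(OC)cc(O[Si](C(C)C)(C(C)C)C(C)C)cc1OC | intermediate (not isolated)
5 | [3,5-dimethoxy-4-(3-methylbut-2-en-1-yl)phenoxy]tri(propan-2-yl)silane | COc1cc(O[Si](C(C)C)(C(C)C)C(C)C)cc(OC)c1CC=C(C)C | intermediate
6 | 3,5-dimethoxy-4-(3-methylbut-2-en-1-yl)phenol | COc1cc(O)cc(OC)c1CC=C(C)C | intermediate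
7 | magnesium 3,5-dimethoxy-4-(3-methylbut-2-en-1-yl)-2-(oxidomethyl)phenolate | [Mg+2].[O-]Cc1c([O-])cc(OC)c(CC=C(C)C)c1OC | intermediate (not isolated)
8 | 6-hydroxy-2,4-dimethoxy-3-(3-methylbut-2-en-1-yl)benzaldehyde | O=Cc1c(O)cc(OC)c(CC=C(C)C)c1OC | intermediate
9 | 2-(hydroxymethyl)-3,5-dimethoxy-4-(3-methylbut-2-en-1-yl)phenol | OCc1c(O)cc(OC)c(CC=C(C)C)c1OC | intermediate
10 | 4-methoxystyrene (1-ethenyl-4-methoxybenzene) | C=Cc1ccc(OC)cc1 | starting material
11 | 3,5-dimethoxy-6-methylidene-4-(3-methylbut-2-en-1-yl)cyclohexa-2,4-dien-1-one | C=C1C(=O)C=C(OC)C(CC=C(C)C)=C1OC | intermediate (not isolated)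
12 | (2S)-5,7-dimethoxy-2-(4-methoxyphenyl)-6-(3-methylbut-2-en-1-yl)-3,4-dihydro-2H-chromene | COc1ccc([C@@H]2CCc3c(cc(OC)c(CC=C(C)C)c3OC)O2)cc1 | target

**Summary**

Total step count: 6. Longest linear sequence: 6 steps (1 → 12).

Steps most likely to fail:

1. Step 6 (Proposed new method). The catalyst may not discriminate the two faces of the styrene well enough without a substituent on the methide carbon, and the quinone methide may be consumed by Friedel–Crafts oligomerisation with electron-rich arene carbons. The fallback uses known chemistry and sets the stereocentre before the ring is closed. It sets out from aldehyde 8. Wittig olefination with 1-(4-methoxyphenyl)-2-(triphenylphosphoranylidene)ethanone (toluene, reflux) should give the chalcone (E)-3-[6-hydroxy-2,4-dimethoxy-3-(3-methylbut-2-en-1-yl)phenyl]-1-(4-methoxyphenyl)prop-2-en-1-one F1. Copper hydride conjugate reduction (Cu(OAc)2, 1,2-bis(diphenylphosphino)benzene, PMHS, t-BuOH, toluene), which should leave the isolated trisubstituted alkene alone, should give the dihydrochalcone 3-[6-hydroxy-2,4-dimethoxy-3-(3-methylbut-2-en-1-yl)phenyl]-1-(4-methoxyphenyl)propan-1-one F2. Noyori asymmetric transfer hydrogenation (RuCl[(R,R)-TsDPEN](p-cymene), HCO2H/Et3N) should give the carbinol 2-[(3R)-3-hydroxy-3-(4-methoxyphenyl)propyl]-3,5-dimethoxy-4-(3-methylbut-2-en-1-yl)phenol F3. Mitsunobu cycloetherification (PPh3, DIAD, THF, 0 °C) with inversion at the carbinol carbon should then close the pyran ring, and the fallback comes back to the route at target 12.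

2. Step 5. The salicylaldehyde may be over-reduced to the ortho-methylphenol (hydride capture of a quinone methide formed from the borate), and the very electron-rich saligenin may self-condense on concentration. The fallback introduces the one-carbon unit at the alcohol oxidation level without hydride and stores it in masked form. It sets out from phenol 6. Boron-templated ortho-hydroxymethylation (PhB(OH)2, paraformaldehyde, cat. propionic acid, toluene, reflux with water removal) should give the stable 5,7-dimethoxy-6-(3-methylbut-2-en-1-yl)-2-phenyl-4H-1,3,2-benzodioxaborinine F4. Transesterification with propane-1,3-diol (THF, rt, neutral) just before use should release the saligenin, and the fallback comes back to the route at 9.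

3. Step 2. The aryl-metal may attack the tertiary end of prenyl bromide (SN2′), giving the reverse-prenyl isomer, or undergo halogen–metal exchange and homocoupling. The fallback uses an electrophile for which both modes of attack give the same product and builds the prenyl group afterwards. It sets out from silyl ether 2, lithiated as before to aryllithium 4. Alkylation with allyl bromide should give [3,5-dimethoxy-4-(prop-2-en-1-yl)phenoxy]tri(propan-2-yl)silane F5. Olefin cross-metathesis with 2-methylbut-2-ene (Grubbs second-generation catalyst, rt) should convert the allyl into the prenyl group, and the fallback comes back to the route at 5.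

**Further compounds**

F1 | step 6 | (E)-3-[6-hydroxy-2,4-dimethoxy-3-(3-methylbut-2-en-1-yl)phenyl]-1-(4-methoxyphenyl)prop-2-en-1-one | COc1ccc(C(=O)/C=C/c2c(O)cc(OC)c(CC=C(C)C)c2OC)cc1
F2 | step 6 | 3-[6-hydroxy-2,4-dimethoxy-3-(3-methylbut-2-en-1-yl)phenyl]-1-(4-methoxyphenyl)propan-1-one | COc1ccc(C(=O)CCc2c(O)cc(OC)c(CC=C(C)C)c2OC)cc1
F3 | step 6 | 2-[(3R)-3-hydroxy-3-(4-methoxyphenyl)propyl]-3,5-dimethoxy-4-(3-methylbut-2-en-1-yl)phenol | COc1ccc([C@H](O)CCc2c(O)cc(OC)c(CC=C(C)C)c2OC)cc1
F4 | step 5 | 5,7-dimethoxy-6-(3-methylbut-2-en-1-yl)-2-phenyl-4H-1,3,2-benzodioxaborinine | COc1cc2c(COB(c3ccccc3)O2)c(OC)c1CC=C(C)C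
F5 | step 2 | [3,5-dimethoxy-4-(prop-2-en-1-yl)phenoxy]tri(propan-2-yl)silane | COc1cc(O[Si](C(C)C)(C(C)C)C(C)C)cc(OC)c1CC=C
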